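## Retrosynthetic overview

1. The (E)-4-hydroxystyryl arm is attached last, by a Heck reaction on the fully deprotected bis(dihydrobenzofuran) aryl chloride, so the acid-sensitive stilbene never sees an acid step.
2. Dihydrofuran ring A (ε-viniferin type, next to the styryl arm) is closed through its C2–O bond by an enantioselective Brønsted-acid cycloisomerisation of a 2-(1,2-diarylvinyl)phenol.
3. That triarylethylene comes from a palladium carbene coupling of the ring-B aryl bromide with a deoxybenzoin tosylhydrazone.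
4. Dihydrofuran ring B (gnetin C type) is closed first by the same C–O ring closure, using the antipodal catalyst, on a tertiary carbinol made from a 2,6-dioxygenated diaryl ketone and a benzyl Grignard reagent.
5. Ring order: dihydrofuran ring B, then dihydrofuran ring A, then the stilbene.

The catalyst enantiomer that experiment shows to give the (2R,3R) ring is used in step 4, and the one that gives the (2S,3S) ring in step 8.

Catalyst for steps 4 and 8: IDPi is the imidodiphosphorimidate HN{P(=NSO2CF3)[3,3'-Ar2-1,1'-binaphthalene-2,2'-diolate]}2 with Ar = 3,5-(CF3)2C6H3; its two binaphthalene units have the same configuration.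

## Route

Step 1
Reactants: 1 1-bromo-3,5-dimethoxybenzene; 2 3,5-dimethoxybenzonitrile
Product: 5 (4-bromo-2,6-dimethoxyphenyl)(3,5-dimethoxyphenyl)methanone, via aryllithium 3 (not isolated), via N-lithio ketimine 4 (not isolated)
Conditions: LiN(iPr)2 (1.1 equiv), THF, −78 °C; then 2, −78 → 0 °C; then 2 M aq HCl, 40 °C
Reagents that add atoms: water, O
Why: Directed ortho-lithiation at the position between the two methoxy groups (an amide base avoids Br/Li exchange), then aryllithium addition to the nitrile, which stops at the ketimine so that hydrolysis gives the hindered diaryl ketone without over-addition.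

Step 2
Reactants: 5 (4-bromo-2,6-dimethoxyphenyl)(3,5-dimethoxyphenyl)methanone
Product: 6 (4-bromo-2-hydroxy-6-methoxyphenyl)(3,5-dimethoxyphenyl)methanone
Conditions: BCl3 (1.2 equiv), CH2Cl2, −78 → 0 °C; then H2O
Reagents that add atoms: none
Why: Chelation-controlled Lewis-acid demethylation, in which BCl3 bridges the carbonyl and one ortho-methoxy oxygen so only that ether is cleaved.

Step 3
Reactants: 6 (4-bromo-2-hydroxy-6-methoxyphenyl)(3,5-dimethoxyphenyl)methanone; 7 4-methoxybenzylmagnesium chloride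
Product: 8 1-(4-bromo-2-hydroxy-6-methoxyphenyl)-1-(3,5-dimethoxyphenyl)-2-(4-methoxyphenyl)ethan-1-ol (racemic)
Conditions: 7 (3.5 equiv, 0.25 M in THF), THF, 0 °C → rt; then sat. aq NH4Cl; used crude
Reagents that add atoms: none
Why: Grignard 1,2-addition to the magnesium-phenoxide-chelated ketone (the first equivalent deprotonates the phenol); the aryl bromide is inert without a catalyst and the racemic carbinol centre is erased in step 4.

Step 4
Reactants: 8 1-(4-bromo-2-hydroxy-6-methoxyphenyl)-1-(3,5-dimethoxyphenyl)-2-(4-methoxyphenyl)ethan-1-ol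
Product: 11 (2R,3R)-6-bromo-3-(3,5-dimethoxyphenyl)-4-methoxy-2-(4-methoxyphenyl)-2,3-dihydro-1-benzofuran, via triarylethylene 9 (not isolated), via benzylic cation 10 (not isolated)
Conditions: IDPi (5 mol%, the enantiomer that gives the (2R,3R) ring), 5 Å MS, CHCl3, 0 °C → rt
Reagents that add atoms: none
Why: Proposed new method: an enantioselective Brønsted-acid dehydrative hydroalkoxylation (cycloisomerisation) of a 2-(1,2-diarylvinyl)phenol, in which the confined acid dehydrates 8 to alkene 9 and protonates it reversibly at the diaryl carbon to give the 4-methoxybenzylic cation 10 as a chiral ion pair; the two C3 epimers of 10 interconvert through 9 (Curtin–Hammett), so the C–O ring closure of the anion-bound phenol is enantio-determining and sets C3 (R) and, anti to the C3 aryl group, C2 (R, trans), while protonation at the other alkene carbon only returns 9 because no ring can close; the closest known reactions are IDPi-catalysed asymmetric intramolecular hydroalkoxylation of alkenols, chiral phosphoric acid additions to quinone methides made in situ, and the racemic acid-mediated quinone-methide closure used for oligostilbene dihydrobenzofurans.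

Step 5
Reactants: 12 1-chloro-3,5-dimethoxybenzene; 13 (4-methoxyphenyl)acetyl chloride
Product: 15 1-(2-chloro-6-hydroxy-4-methoxyphenyl)-2-(4-methoxyphenyl)ethan-1-one, via dimethoxy ketone 14 (not isolated)
Conditions: AlCl3 (2.6 equiv), ClCH2CH2Cl, 0 → 50 °C; then ice/H2O
Reagents that add atoms: none
Why: Friedel–Crafts acylation at the position para to one methoxy group and flanked by Cl (not the more hindered site between the two methoxy groups), after which excess AlCl3 cleaves the methoxy group chelated to the new ketone.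

Step 6
Reactants: 15 1-(2-chloro-6-hydroxy-4-methoxyphenyl)-2-(4-methoxyphenyl)ethan-1-one
Product: 16 N'-[1-(2-chloro-6-hydroxy-4-methoxyphenyl)-2-(4-methoxyphenyl)ethylidene]-4-methylbenzenesulfonohydrazide
Conditions: TsNHNH2 (1.2 equiv), MeOH, 65 °C
Reagents that add atoms: 4-methylbenzenesulfonohydrazide, Cc1ccc(cc1)S(=O)(=O)NN
Why: Hydrazone condensation of the ketone, helped by the ortho-phenol hydrogen bond, gives the crystalline N-tosylhydrazone.

Step 7
Reactants: 11 (2R,3R)-6-bromo-3-(3,5-dimethoxyphenyl)-4-methoxy-2-(4-methoxyphenyl)-2,3-dihydro-1-benzofuran; 16 the N-tosylhydrazone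
Product: 18 3-chloro-2-{1-[(2R,3R)-3-(3,5-dimethoxyphenyl)-4-methoxy-2-(4-methoxyphenyl)-2,3-dihydro-1-benzofuran-6-yl]-2-(4-methoxyphenyl)ethenyl}-5-methoxyphenol (E/Z mixture), via diazo compound 17 (not isolated)
Conditions: Pd2(dba)3 (2.5 mol%), XPhos (10 mol%), LiOtBu (3.5 equiv), 1,4-dioxane, 80 °C
Reagents that add atoms: none
Why: Barluenga-type palladium carbene cross-coupling, in which base turns the hydrazone into diazo compound 17, the aryl–palladium bromide from 11 forms a carbene, and aryl migration then β-hydride elimination give the triarylethylene; the aryl bromide reacts far faster than the aryl chloride at 80 °C, and the alkene geometry does not matter for step 8.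

Step 8
Reactants: 18 the triarylethylene phenol
Product: 20 (2S,3S)-4-chloro-3-[(2R,3R)-3-(3,5-dimethoxyphenyl)-4-methoxy-2-(4-methoxyphenyl)-2,3-dihydro-1-benzofuran-6-yl]-6-methoxy-2-(4-methoxyphenyl)-2,3-dihydro-1-benzofuran, via benzylic cation 19 (not isolated)
Conditions: IDPi (5 mol%, the antipode that leads to the (2S,3S) ring), 5 Å MS, CHCl3, −20 → 0 °C
Reagents that add atoms: none
Why: Proposed new method: the same enantioselective Brønsted-acid cycloisomerisation as in step 4, here starting from the preformed alkene, in which reversible protonation of either alkene isomer gives the equilibrating 4-methoxybenzylic cation 19 and the anion-directed C–O closure by the ortho-phenol sets C3 (S) and trans C2 (S); control comes from the antipodal catalyst because the existing stereocentres are remote, and the low temperature keeps the aryl ether of ring B from re-ionising; the closest known reactions are IDPi-catalysed asymmetric hydroalkoxylation and the racemic acid cyclisation of 2-hydroxystilbenes to 2-aryl-dihydrobenzofurans.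

Step 9
Reactants: 20 the hexamethyl bis(dihydrobenzofuran) chloride
Product: 21 (2S,3S)-4-chloro-3-[(2R,3R)-3-(3,5-dihydroxyphenyl)-4-hydroxy-2-(4-hydroxyphenyl)-2,3-dihydro-1-benzofuran-6-yl]-2-(4-hydroxyphenyl)-2,3-dihydro-1-benzofuran-6-ol
Conditions: BBr3 (12 equiv), CH2Cl2, −78 → 0 °C; then H2O
Reagents that add atoms: none
Why: BBr3 cleavage of all six aryl methyl ethers, done before the stilbene exists so no acid-triggered stilbene cyclisation can occur; any reversible opening of a benzylic C2–O bond re-closes to the trans ring and leaves C3 untouched.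

Step 10
Reactants: 21 the hexaphenol aryl chloride; 22 4-ethenylphenyl acetate (4-acetoxystyrene)
Product: 24 (2S,3S)-3-[(2R,3R)-3-(3,5-dihydroxyphenyl)-4-hydroxy-2-(4-hydroxyphenyl)-2,3-dihydro-1-benzofuran-6-yl]-2-(4-hydroxyphenyl)-4-[(E)-2-(4-hydroxyphenyl)ethenyl]-2,3-dihydro-1-benzofuran-6-ol, via monoacetate 23 (not isolated)
Conditions: Pd2(dba)3 (2.5 mol%), P(t-Bu)3·HBF4 (10 mol%), Cy2NMe (3 equiv), 1,4-dioxane, 110 °C; then K2CO3 (cat.), MeOH, rt
Reagents that add atoms: none
Why: Mizoroki–Heck reaction with a bulky electron-rich phosphine for the aryl chloride gives the (E)-stilbene by syn-insertion and syn-β-hydride elimination under non-acidic conditions, and mild methanolysis removes the acetate without touching the four stereocentres.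

## Compound list

1 | 1-bromo-3,5-dimethoxybenzene | COc1cc(Br)cc(OC)c1 | starting material
2 | 3,5-dimethoxybenzonitrile | COc1cc(cc(OC)c1)C#N | starting material
3 | (4-bromo-2,6-dimethoxyphenyl)lithium | [Li]c1c(OC)cc(Br)cc1OC | intermediate
4 | N-lithio (4-bromo-2,6-dimethoxyphenyl)(3,5-dimethoxyphenyl)methanimine | [Li]N=C(c1cc(OC)cc(OC)c1)c1c(OC)cc(Br)cc1OC | intermediate
5 | (4-bromo-2,6-dimethoxyphenyl)(3,5-dimethoxyphenyl)methanone | COc1cc(cc(OC)c1)C(=O)c1c(OC)cc(Br)cc1OC | intermediate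
6 | (4-bromo-2-hydroxy-6-methoxyphenyl)(3,5-dimethoxyphenyl)methanone | COc1cc(cc(OC)c1)C(=O)c1c(O)cc(Br)cc1OC | intermediate
7 | 4-methoxybenzylmagnesium chloride (0.25 M in THF) | COc1ccc(C[Mg]Cl)cc1 | starting material
8 | 1-(4-bromo-2-hydroxy-6-methoxyphenyl)-1-(3,5-dimethoxyphenyl)-2-(4-methoxyphenyl)ethan-1-ol, racemic | COc1ccc(CC(O)(c2cc(OC)cc(OC)c2)c2c(O)cc(Br)cc2OC)cc1 | intermediate
9 | 5-bromo-2-[1-(3,5-dimethoxyphenyl)-2-(4-methoxyphenyl)ethenyl]-3-methoxyphenol, E/Z mixture | COc1ccc(C=C(c2cc(OC)cc(OC)c2)c2c(O)cc(Br)cc2OC)cc1 | intermediate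
10 | 2-(4-bromo-2-hydroxy-6-methoxyphenyl)-2-(3,5-dimethoxyphenyl)-1-(4-methoxyphenyl)ethyl cation (ion pair with the catalyst anion, both C2 epimers) | COc1ccc([CH+]C(c2cc(OC)cc(OC)c2)c2c(O)cc(Br)cc2OC)cc1 | intermediate
11 | (2R,3R)-6-bromo-3-(3,5-dimethoxyphenyl)-4-methoxy-2-(4-methoxyphenyl)-2,3-dihydro-1-benzofuran | Brc1cc(OC)c2c(c1)O[C@@H](c1ccc(OC)cc1)[C@@H]2c1cc(OC)cc(OC)c1 | intermediate
12 | 1-chloro-3,5-dimethoxybenzene | COc1cc(Cl)cc(OC)c1 | starting material
13 | (4-methoxyphenyl)acetyl chloride | COc1ccc(CC(Cl)=O)cc1 | starting material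
14 | 1-(2-chloro-4,6-dimethoxyphenyl)-2-(4-methoxyphenyl)ethan-1-one | COc1ccc(CC(=O)c2c(Cl)cc(OC)cc2OC)cc1 | intermediate
15 | 1-(2-chloro-6-hydroxy-4-methoxyphenyl)-2-(4-methoxyphenyl)ethan-1-one | COc1ccc(CC(=O)c2c(Cl)cc(OC)cc2O)cc1 | intermediate
16 | N'-[1-(2-chloro-6-hydroxy-4-methoxyphenyl)-2-(4-methoxyphenyl)ethylidene]-4-methylbenzenesulfonohydrazide | COc1ccc(CC(=NNS(=O)(=O)c2ccc(C)cc2)c2c(Cl)cc(OC)cc2O)cc1 | intermediate
17 | 3-chloro-2-[1-diazo-2-(4-methoxyphenyl)ethyl]-5-methoxyphenol (as its lithium phenoxide in the flask) | COc1ccc(CC(=[N+]=[N-])c2c(Cl)cc(OC)cc2O)cc1 | intermediate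
18 | 3-chloro-2-{1-[(2R,3R)-3-(3,5-dimethoxyphenyl)-4-methoxy-2-(4-methoxyphenyl)-2,3-dihydro-1-benzofuran-6-yl]-2-(4-methoxyphenyl)ethenyl}-5-methoxyphenol, E/Z mixture | COc1ccc(C=C(c2cc(OC)c3c(c2)O[C@@H](c2ccc(OC)cc2)[C@@H]3c2cc(OC)cc(OC)c2)c2c(Cl)cc(OC)cc2O)cc1 | intermediate
19 | 2-(2-chloro-6-hydroxy-4-methoxyphenyl)-2-[(2R,3R)-3-(3,5-dimethoxyphenyl)-4-methoxy-2-(4-methoxyphenyl)-2,3-dihydro-1-benzofuran-6-yl]-1-(4-methoxyphenyl)ethyl cation (ion pair with the catalyst anion) | COc1ccc([CH+]C(c2cc(OC)c3c(c2)O[C@@H](c2ccc(OC)cc2)[C@@H]3c2cc(OC)cc(OC)c2)c2c(Cl)cc(OC)cc2O)cc1 | intermediate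
20 | (2S,3S)-4-chloro-3-[(2R,3R)-3-(3,5-dimethoxyphenyl)-4-methoxy-2-(4-methoxyphenyl)-2,3-dihydro-1-benzofuran-6-yl]-6-methoxy-2-(4-methoxyphenyl)-2,3-dihydro-1-benzofuran | Clc1cc(OC)cc2c1[C@H](c1cc(OC)c3c(c1)O[C@@H](c1ccc(OC)cc1)[C@@H]3c1cc(OC)cc(OC)c1)[C@@H](c1ccc(OC)cc1)O2 | intermediate
21 | (2S,3S)-4-chloro-3-[(2R,3R)-3-(3,5-dihydroxyphenyl)-4-hydroxy-2-(4-hydroxyphenyl)-2,3-dihydro-1-benzofuran-6-yl]-2-(4-hydroxyphenyl)-2,3-dihydro-1-benzofuran-6-ol | Clc1cc(O)cc2c1[C@H](c1cc(O)c3c(c1)O[C@@H](c1ccc(O)cc1)[C@@H]3c1cc(O)cc(O)c1)[C@@H](c1ccc(O)cc1)O2 | intermediate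
22 | 4-ethenylphenyl acetate (4-acetoxystyrene) | CC(=O)Oc1ccc(C=C)cc1 | starting material
23 | 4-[(E)-2-{(2S,3S)-3-[(2R,3R)-3-(3,5-dihydroxyphenyl)-4-hydroxy-2-(4-hydroxyphenyl)-2,3-dihydro-1-benzofuran-6-yl]-6-hydroxy-2-(4-hydroxyphenyl)-2,3-dihydro-1-benzofuran-4-yl}ethenyl]phenyl acetate | CC(=O)Oc1ccc(/C=C/c2cc(O)cc3c2[C@H](c2cc(O)c4c(c2)O[C@@H](c2ccc(O)cc2)[C@@H]4c2cc(O)cc(O)c2)[C@@H](c2ccc(O)cc2)O3)cc1 | intermediate
24 | (2S,3S)-3-[(2R,3R)-3-(3,5-dihydroxyphenyl)-4-hydroxy-2-(4-hydroxyphenyl)-2,3-dihydro-1-benzofuran-6-yl]-2-(4-hydroxyphenyl)-4-[(E)-2-(4-hydroxyphenyl)ethenyl]-2,3-dihydro-1-benzofuran-6-ol (CNP0188679.4) | Oc1ccc(/C=C/c2cc(O)cc3c2[C@H](c2cc(O)c4c(c2)O[C@@H](c2ccc(O)cc2)[C@@H]4c2cc(O)cc(O)c2)[C@@H](c2ccc(O)cc2)O3)cc1 | target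

## Step count and risks

Total steps: 10. Longest linear sequence: 8 steps (steps 1–4, then 7–10); steps 5–6 are a two-step side branch.

Steps most likely to fail:

Step 4 (new method). The cyclisation may give low enantioselectivity if the ion pair is loose, if an achiral background closure competes, or if the water released slows the catalyst. The fallback sets out from 8 and comes back at 11. Treating 8 with p-TsOH·H2O (10 mol%) in toluene at rt, the known racemic acid-mediated closure, gives the trans bromide as a racemate, that is 11 together with its enantiomer (2S,3S)-6-bromo-3-(3,5-dimethoxyphenyl)-4-methoxy-2-(4-methoxyphenyl)-2,3-dihydro-1-benzofuran F1. Preparative chiral SFC separates the two and 11 is carried on.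

Step 7. The hydrazone is hindered on both ortho sides and carries a free phenol, and its aryl chloride could undergo intramolecular N-arylation to an indazole or compete with the bromide of 11. The fallback sets out from 11 and comes back at 18, replacing the palladium carbene coupling by organolithium addition.
- Vilsmeier–Haack formylation of 12 (POCl3, DMF) gives 2-chloro-4,6-dimethoxybenzaldehyde F2.
- Bromine–lithium exchange on 11 (n-BuLi, THF, −78 °C) gives [(2R,3R)-3-(3,5-dimethoxyphenyl)-4-methoxy-2-(4-methoxyphenyl)-2,3-dihydro-1-benzofuran-6-yl]lithium F3.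
- F3 adds to F2 to give (2-chloro-4,6-dimethoxyphenyl)[(2R,3R)-3-(3,5-dimethoxyphenyl)-4-methoxy-2-(4-methoxyphenyl)-2,3-dihydro-1-benzofuran-6-yl]methanol F4.
- Dess–Martin oxidation gives (2-chloro-4,6-dimethoxyphenyl)[(2R,3R)-3-(3,5-dimethoxyphenyl)-4-methoxy-2-(4-methoxyphenyl)-2,3-dihydro-1-benzofuran-6-yl]methanone F5.
- BCl3 (1.1 equiv, CH2Cl2, −78 °C) cleaves the ketone-chelated methoxy group to give (2-chloro-6-hydroxy-4-methoxyphenyl)[(2R,3R)-3-(3,5-dimethoxyphenyl)-4-methoxy-2-(4-methoxyphenyl)-2,3-dihydro-1-benzofuran-6-yl]methanone F6.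
- Addition of 7 gives 1-(2-chloro-6-hydroxy-4-methoxyphenyl)-1-[(2R,3R)-3-(3,5-dimethoxyphenyl)-4-methoxy-2-(4-methoxyphenyl)-2,3-dihydro-1-benzofuran-6-yl]-2-(4-methoxyphenyl)ethan-1-ol F7.
- Under the conditions of step 8, F7 loses water to give 18 in the flask and goes on to 20.

Step 8 (new method). The antipodal catalyst may not override the substrate, or the acid may re-open dihydrofuran ring B. The fallback sets out from 18 and comes back at 20. An achiral acid, (PhO)2P(O)OH (10 mol%) in toluene at 0 °C → rt, closes the ring without facial control and gives 20 together with its diastereomer (2R,3R)-4-chloro-3-[(2R,3R)-3-(3,5-dimethoxyphenyl)-4-methoxy-2-(4-methoxyphenyl)-2,3-dihydro-1-benzofuran-6-yl]-6-methoxy-2-(4-methoxyphenyl)-2,3-dihydro-1-benzofuran F8. Because ring B is already enantiopure the two are diastereomers, and silica gel chromatography or preparative HPLC gives 20.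

## Further compounds

F1 | step 4 | (2S,3S)-6-bromo-3-(3,5-dimethoxyphenyl)-4-methoxy-2-(4-methoxyphenyl)-2,3-dihydro-1-benzofuran | Brc1cc(OC)c2c(c1)O[C@H](c1ccc(OC)cc1)[C@H]2c1cc(OC)cc(OC)c1
F2 | step 7 | 2-chloro-4,6-dimethoxybenzaldehyde | COc1cc(Cl)c(C=O)c(OC)c1
F3 | step 7 | [(2R,3R)-3-(3,5-dimethoxyphenyl)-4-methoxy-2-(4-methoxyphenyl)-2,3-dihydro-1-benzofuran-6-yl]lithium | [Li]c1cc(OC)c2c(c1)O[C@@H](c1ccc(OC)cc1)[C@@H]2c1cc(OC)cc(OC)c1
F4 | step 7 | (2-chloro-4,6-dimethoxyphenyl)[(2R,3R)-3-(3,5-dimethoxyphenyl)-4-methoxy-2-(4-methoxyphenyl)-2,3-dihydro-1-benzofuran-6-yl]methanol, both carbinol epimers | OC(c1cc(OC)c2c(c1)O[C@@H](c1ccc(OC)cc1)[C@@H]2c1cc(OC)cc(OC)c1)c1c(Cl)cc(OC)cc1OC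
F5 | step 7 | (2-chloro-4,6-dimethoxyphenyl)[(2R,3R)-3-(3,5-dimethoxyphenyl)-4-methoxy-2-(4-methoxyphenyl)-2,3-dihydro-1-benzofuran-6-yl]methanone | O=C(c1cc(OC)c2c(c1)O[C@@H](c1ccc(OC)cc1)[C@@H]2c1cc(OC)cc(OC)c1)c1c(Cl)cc(OC)cc1OC
F6 | step 7 | (2-chloro-6-hydroxy-4-methoxyphenyl)[(2R,3R)-3-(3,5-dimethoxyphenyl)-4-methoxy-2-(4-methoxyphenyl)-2,3-dihydro-1-benzofuran-6-yl]methanone | O=C(c1cc(OC)c2c(c1)O[C@@H](c1ccc(OC)cc1)[C@@H]2c1cc(OC)cc(OC)c1)c1c(Cl)cc(OC)cc1O
F7 | step 7 | 1-(2-chloro-6-hydroxy-4-methoxyphenyl)-1-[(2R,3R)-3-(3,5-dimethoxyphenyl)-4-methoxy-2-(4-methoxyphenyl)-2,3-dihydro-1-benzofuran-6-yl]-2-(4-methoxyphenyl)ethan-1-ol, both carbinol epimers | COc1ccc(CC(O)(c2cc(OC)c3c(c2)O[C@@H](c2ccc(OC)cc2)[C@@H]3c2cc(OC)cc(OC)c2)c2c(Cl)cc(OC)cc2O)cc1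
F8 | step 8 | (2R,3R)-4-chloro-3-[(2R,3R)-3-(3,5-dimethoxyphenyl)-4-methoxy-2-(4-methoxyphenyl)-2,3-dihydro-1-benzofuran-6-yl]-6-methoxy-2-(4-methoxyphenyl)-2,3-dihydro-1-benzofuran | Clc1cc(OC)cc2c1[C@@H](c1cc(OC)c3c(c1)O[C@@H](c1ccc(OC)cc1)[C@@H]3c1cc(OC)cc(OC)c1)[C@H](c1ccc(OC)cc1)O2
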